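**Retrosynthetic overview**
1. Feature: C3 (germacrane numbering) is the sp2 bridgehead of the 11-oxabicyclo[6.2.1]undecane core, shared by the ten-membered carbocycle C1–C10 and the 3(2H)-furanone (O, C10, C1, C2, C3). It is at the acyl oxidation level and bonded only to C2, C4 and the oxygen on C10, so it is excised as CO.
2. This cuts C3–C4 and C2–C3 (Pd/Cu carbonylative macrocyclisation of a C4 vinyl iodide onto the C1≡C2 terminal alkyne) and O10–C3 (transannular furanone closure), leaving an open chain on the C6–C7 butyrolactone.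
3. The seco chain is cut at C7–C8 (Hosomi–Sakurai union of a 3-(silylmethyl)butenolide with a citramalic acid-derived aldehyde), the butenolide at C7=C11 (ring-closing metathesis) and at C5–C6 (catalytic asymmetric alkynylation of acrolein).
4. Ring order: butenolide, then α-methylene-γ-butyrolactone, then ten-membered carbocycle (CO insertion), then the 3(2H)-furanone oxygen bridge; O15 desilylation ends the route.

Key step: step 15

Remarks: germacrane numbering is used in names and comments (C1 ketone, C2=C3, C4(C15)=C5, C6 lactone carbinol, C7, C8 acyloxy, C9, C10 quaternary with C14, C11=C13, C12 lactone carbonyl). Assumption: the (R,R)-ProPhenol/dimethylzinc catalyst is taken to deliver the alkynyl group to the Re face of acrolein; if the sense proves opposite, the (S,S) ligand is used in step 1.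

**Route**

Step 1
Reactants: 1 tert-butyl(diphenyl)(prop-2-ynyloxy)silane; 2 acrolein
Product: 3 (3S)-6-[tert-butyl(diphenyl)silyl]oxyhex-1-en-4-yn-3-ol
Conditions: 1 (3 equiv), Me2Zn (3 equiv), (R,R)-ProPhenol (10 mol%), Ph3P=O (20 mol%), toluene, 0 °C; then 2, 0–4 °C; aq. NH4Cl
Reagents that add atoms: none
Why: Dinuclear zinc amino alcohol (ProPhenol) catalysed asymmetric alkynylation, in which the alkynylzinc made from 1 and Me2Zn adds 1,2 to the enal inside the chiral pocket, Re-face delivery setting C6 as (S).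

Step 2
Reactants: 3 (3S)-6-[tert-butyl(diphenyl)silyl]oxyhex-1-en-4-yn-3-ol
Product: 5 (3S,4Z)-6-[tert-butyl(diphenyl)silyl]oxy-5-iodohexa-1,4-dien-3-ol, via the sodium 1,2-oxaluminol-2-uide (cyclic C4 vinylalanate bound to O6) 4 (not isolated)
Conditions: Red-Al, THF, −20 → 0 °C; EtOAc; I2, THF, −78 → −20 °C; aq. Rochelle salt/Na2S2O3
Reagents that add atoms: iodine, II
Why: Hydroxyl-directed trans-hydroalumination of the propargylic alcohol delivers hydride to C5 and aluminium to C4 through a five-membered oxaaluminacycle, and iodinolysis with retention puts iodine on C4 cis to C6 (Z), the cold quench keeping the β-silyloxy vinylalanate from eliminating to an allene.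

Step 3
Reactants: 6 ethyl 2-[(trimethylsilyl)methyl]prop-2-enoate
Product: 7 2-[(trimethylsilyl)methyl]prop-2-enoic acid
Conditions: LiOH, THF/H2O, 0 °C → rt; 1 M HCl to pH 3, 0 °C
Reagents that add atoms: lithium hydroxide, [Li+].[OH-]
Why: Ester saponification, with cold and mild acidification so that the allylsilane is not protodesilylated.

Step 4
Reactants: 5 (3S,4Z)-6-[tert-butyl(diphenyl)silyl]oxy-5-iodohexa-1,4-dien-3-ol; 7 2-[(trimethylsilyl)methyl]prop-2-enoic acid
Product: 8 (3S,4Z)-6-[tert-butyl(diphenyl)silyl]oxy-5-iodohexa-1,4-dien-3-yl 2-[(trimethylsilyl)methyl]prop-2-enoate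
Conditions: DCC, DMAP (cat.), CH2Cl2, 0 °C → rt
Reagents that add atoms: none
Why: Steglich carbodiimide esterification of the secondary C6 alcohol under neutral conditions that leave the allylsilane, vinyl iodide and C6 configuration untouched.

Step 5
Reactants: 8 (3S,4Z)-6-[tert-butyl(diphenyl)silyl]oxy-5-iodohexa-1,4-dien-3-yl 2-[(trimethylsilyl)methyl]prop-2-enoate
Product: 9 (5S)-5-[(1Z)-3-[tert-butyl(diphenyl)silyl]oxy-2-iodoprop-1-enyl]-3-[(trimethylsilyl)methyl]furan-2(5H)-one
Conditions: Grubbs II (10 mol%), toluene (5 mM), 80 °C, no base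
Reagents that add atoms: none
Why: Ring-closing metathesis between the C7 vinyl group and the 1,1-disubstituted acrylate forms C7=C11 with loss of ethylene, the trisubstituted iodoalkene being inert and the base-free medium avoiding γ-deprotonation (racemisation at C6).

Step 6
Reactants: 10 (S)-citramalic acid
Product: 11 2-[(4S)-2,2,4-trimethyl-5-oxo-1,3-dioxolan-4-yl]acetic acid
Conditions: 2,2-dimethoxypropane, p-TsOH (cat.), rt
Reagents that add atoms: 2,2-dimethoxypropane, COC(C)(C)OC
Why: Acetalisation engages the α-hydroxy acid selectively as the five-membered dioxolanone and leaves the CH2CO2H group (future C8) free, without touching the C10 centre.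

Step 7
Reactants: 11 2-[(4S)-2,2,4-trimethyl-5-oxo-1,3-dioxolan-4-yl]acetic acid
Product: 13 (3S)-3-hydroxy-3-methyloxolan-2-one, via (5S)-5-(2-hydroxyethyl)-2,2,5-trimethyl-1,3-dioxolan-4-one 12 (not isolated)
Conditions: BH3·THF, THF, 0 °C → rt; MeOH; then p-TsOH (cat.), CH2Cl2, rt
Reagents that add atoms: none
Why: Borane reduces the free carboxylic acid chemoselectively in the presence of the dioxolanone, and acid-catalysed translactonisation of the resulting primary alcohol onto the dioxolanone carbonyl releases acetone and the tertiary hydroxyl.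

Step 8
Reactants: 13 (3S)-3-hydroxy-3-methyloxolan-2-one
Product: 14 (3S)-3-methyloxolane-2,3-diol (lactol, both anomers)
Conditions: DIBAL-H (2.2 equiv), CH2Cl2, −78 °C; Rochelle salt
Reagents that add atoms: none
Why: Partial DIBAL-H reduction of the lactone stops at the aluminium hemiacetal at −78 °C (the first equivalent is consumed by the tertiary hydroxyl), giving the lactol on work-up.

Step 9
Reactants: 14 (3S)-3-methyloxolane-2,3-diol
Product: 15 (3S)-3-methylpent-4-yne-1,3-diol
Conditions: dimethyl (1-diazo-2-oxopropyl)phosphonate, K2CO3, MeOH, 0 °C → rt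
Reagents that add atoms: dimethyl (1-diazo-2-oxopropyl)phosphonate, CC(=O)C(=[N+]=[N-])P(=O)(OC)OC
Why: Ohira–Bestmann (Seyferth–Gilbert) homologation of the open hydroxy aldehyde form of the lactol adds C2 and gives the terminal alkyne, C10 having no α-hydrogen and so being configurationally safe.

Step 10
Reactants: 15 (3S)-3-methylpent-4-yne-1,3-diol
Product: 16 (3S)-3-methyl-1,3-bis(triethylsilyloxy)pent-4-yne
Conditions: TESOTf (2.4 equiv), 2,6-lutidine, CH2Cl2, −78 → 0 °C
Reagents that add atoms: triethylsilyl trifluoromethanesulfonate, CC[Si](CC)(CC)OS(=O)(=O)C(F)(F)F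
Why: Silyl triflate with a hindered pyridine base silylates both the primary and the hindered tertiary hydroxyl without touching the terminal alkyne C–H.

Step 11
Reactants: 16 (3S)-3-methyl-1,3-bis(triethylsilyloxy)pent-4-yne
Product: 17 (3S)-3-methyl-3-(triethylsilyloxy)pent-4-ynal
Conditions: (COCl)2, DMSO, CH2Cl2, −78 → −30 °C; Et3N, −78 °C → rt
Reagents that add atoms: none
Why: Direct Swern oxidation of a primary triethylsilyl ether, in which chlorodimethylsulfonium chloride cleaves only the unhindered primary silyl ether and oxidises the alkoxysulfonium to the C8 aldehyde while the tertiary silyl ether stays.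

Step 12
Reactants: 9 (5S)-5-[(1Z)-3-[tert-butyl(diphenyl)silyl]oxy-2-iodoprop-1-enyl]-3-[(trimethylsilyl)methyl]furan-2(5H)-one; 17 (3S)-3-methyl-3-(triethylsilyloxy)pent-4-ynal
Product: 18 (4R,5S)-5-[(1Z)-3-[tert-butyl(diphenyl)silyl]oxy-2-iodoprop-1-enyl]-4-[(1R,3S)-1-hydroxy-3-methyl-3-(triethylsilyloxy)pent-4-ynyl]-3-methylideneoxolan-2-one
Conditions: BF3·OEt2 (2 equiv), CH2Cl2, −78 → −30 °C; aq. NaHCO3
Reagents that add atoms: none
Why: Proposed new method: the BF3-bound aldehyde is attacked by C7, the γ-carbon of the allylsilane held in the butenolide (Si–C13–C11=C7), anti to the C–Si bond and on the ring face opposite the C6 alkenyl group (6,7-trans), and loss of the silyl group from the β-silyl cation unveils C11=C13, the open antiperiplanar transition state of this E-crotylsilane-type donor giving the 7,8-syn relation (8R) where a closed allylmetal transition state would give the 8-epimer; the closest known reaction type is the Lewis acid-mediated Hosomi–Sakurai addition of 2-(trimethylsilylmethyl)acrylates to aldehydes to give α-methylene-γ-butyrolactones, not yet shown for a donor held in a butenolide ring.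

Step 13
Reactants: 18 the seco alcohol of step 12; 19 (R)-2-methylbutanoic acid
Product: 20 (1R,3S)-1-{(2S,3R)-2-[(1Z)-3-[tert-butyl(diphenyl)silyl]oxy-2-iodoprop-1-enyl]-4-methylidene-5-oxooxolan-3-yl}-3-methyl-3-(triethylsilyloxy)pent-4-ynyl (2R)-2-methylbutanoate
Conditions: 19 (2 equiv), DCC, DMAP (0.2 equiv), CH2Cl2, 0 °C → rt
Reagents that add atoms: none
Why: Steglich esterification at O8 with only catalytic DMAP at low temperature avoids the ketene pathway that would epimerise the α-centre of 19, and acylation also blocks O8-to-C12 translactonisation.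

Step 14
Reactants: 20 the O8 ester of step 13
Product: 21 (1R,3S)-1-{(2S,3R)-2-[(1Z)-3-[tert-butyl(diphenyl)silyl]oxy-2-iodoprop-1-enyl]-4-methylidene-5-oxooxolan-3-yl}-3-hydroxy-3-methylpent-4-ynyl (2R)-2-methylbutanoate
Conditions: CSA (0.2 equiv), MeOH/CH2Cl2 (1:1), 0 °C
Reagents that add atoms: none
Why: Acid-catalysed methanolysis removes the triethylsilyl ether selectively, the primary tert-butyldiphenylsilyl ether, the esters and the tertiary propargylic alcohol being stable to these conditions.

Step 15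
Reactants: 21 the open-chain iodo alkynol of step 14; 22 carbon monoxide
Product: 23 (6R,7R,8R,10S)-15-[tert-butyl(diphenyl)silyl]oxy-10-hydroxy-8-[(2R)-2-methylbutanoyl]oxy-3-oxogermacra-4Z,11(13)-dien-1-yn-12,6-olide (ten-membered cross-conjugated enynone trans-fused at C6–C7 to the α-methylene lactone)
Conditions: PdCl2(PPh3)2 (15 mol%), CuI (10 mol%), Et3N (5 equiv), CO (1–3 bar), degassed THF, 35 °C, 21 added by syringe pump over 12 h to 1 mM
Reagents that add atoms: none
Why: Proposed new method: Pd(0) inserts into the C4–I bond with retention, CO inserts to give the C3 acylpalladium held cis to C6, the C2 copper acetylide formed from the terminal alkyne with CuI/Et3N transmetallates, and C(acyl)–C(sp) reductive elimination from an eleven-membered palladacycle forms the C3–C4 and C2–C3 bonds in one operation. The closest known reaction type is the Pd/Cu carbonylative Sonogashira coupling of vinyl or aryl iodides with terminal alkynes (also with tertiary propargylic alcohols), together with carbonylative Stille closures of macrocyclic dienones; closing a ten-membered ring this way is the extrapolation. The ten-membered carbocycle C1–C10 closes end to end by this reductive elimination, the direct non-carbonylative coupling being excluded intramolecularly because it would need a nine-membered 1,3-enyne ring that cannot hold the linear C10–C1–C2–C4 unit. No stereocentre is formed: the Z geometry of C4=C5 passes through palladium with retention and C6, C7, C8, C10 and the side-chain centre are not touched. The step needs ring closure over oligomerisation and CO insertion plus alkynyl transfer over Heck-type acylpalladation of C11=C13; slow addition at high dilution under CO answers the first, and the second is secured because the Z iodide, the trans lactone and the fully substituted C10 fold C2 toward C3 while insertion into C11=C13 would build a strained bridged bicycle across the trans lactone. The tertiary O10–H is too hindered to trap the acylpalladium (it would need a nine-membered lactone), and Glaser coupling is suppressed by rigorous exclusion of oxygen.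

Step 16
Reactants: 23 the ten-membered enynone of step 15
Product: 26 (6R,7R,8R,10S)-15-[tert-butyl(diphenyl)silyl]oxy-8-[(2R)-2-methylbutanoyl]oxy-1-oxo-3,10-epoxygermacra-2,4Z,11(13)-trien-12,6-olide, via the 10-hydroxy-1,3-dioxo compound (C1 hydrate of the ynone) 24 (not isolated), via the 3-hydroxy-3,10-epoxy hemiketal 25 (not isolated)
Conditions: (p-CF3C6H4)3PAuCl (5 mol%), AgOTf (5 mol%), toluene, H2O (2 equiv), rt
Reagents that add atoms: water, O
Why: Gold(I)-catalysed cyclisation of a γ-hydroxy alkynone to a 3(2H)-furanone, here transannular: conjugate hydration at C1, 5-exo-trig attack of O10 on the C3 carbonyl and loss of water give the bridged furanone with no stereocentre changed.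

Step 17
Reactants: 26 the O15 silyl ether of the target
Product: 27 (6R,7R,8R,10S)-15-hydroxy-8-[(2R)-2-methylbutanoyl]oxy-1-oxo-3,10-epoxygermacra-2,4Z,11(13)-trien-12,6-olide (CNP0307052.2)
Conditions: HF·pyridine, pyridine, THF, 0 °C → rt
Reagents that add atoms: none
Why: Fluoride-driven desilylation under buffered conditions frees the C15 allylic alcohol without touching the α-methylene lactone, the furanone or the C8 ester.

**Compound list**
1 | tert-butyl(diphenyl)(prop-2-ynyloxy)silane | C#CCO[Si](c1ccccc1)(c1ccccc1)C(C)(C)C | starting material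
2 | acrolein | C=CC=O | starting material
3 | (3S)-6-[tert-butyl(diphenyl)silyl]oxyhex-1-en-4-yn-3-ol | C=C[C@H](O)C#CCO[Si](c1ccccc1)(c1ccccc1)C(C)(C)C | intermediate
4 | sodium (5S)-3-{[tert-butyl(diphenyl)silyl]oxymethyl}-5-ethenyl-2,2-bis(2-methoxyethoxy)-2,5-dihydro-1,2-oxaluminol-2-uide | C=C[C@H]1C=C(CO[Si](c2ccccc2)(c2ccccc2)C(C)(C)C)[Al-](OCCOC)(OCCOC)O1.[Na+] | intermediate
5 | (3S,4Z)-6-[tert-butyl(diphenyl)silyl]oxy-5-iodohexa-1,4-dien-3-ol | C=C[C@H](O)/C=C(/CO[Si](c1ccccc1)(c1ccccc1)C(C)(C)C)I | intermediate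
6 | ethyl 2-[(trimethylsilyl)methyl]prop-2-enoate | C=C(C[Si](C)(C)C)C(=O)OCC | starting material
7 | 2-[(trimethylsilyl)methyl]prop-2-enoic acid | C=C(C[Si](C)(C)C)C(=O)O | intermediate
8 | (3S,4Z)-6-[tert-butyl(diphenyl)silyl]oxy-5-iodohexa-1,4-dien-3-yl 2-[(trimethylsilyl)methyl]prop-2-enoate | C=C(C[Si](C)(C)C)C(=O)O[C@@H](C=C)/C=C(/CO[Si](c1ccccc1)(c1ccccc1)C(C)(C)C)I | intermediate
9 | (5S)-5-[(1Z)-3-[tert-butyl(diphenyl)silyl]oxy-2-iodoprop-1-enyl]-3-[(trimethylsilyl)methyl]furan-2(5H)-one | O=C1O[C@H](/C=C(/CO[Si](c2ccccc2)(c2ccccc2)C(C)(C)C)I)C=C1C[Si](C)(C)C | intermediate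
10 | (S)-citramalic acid | OC(=O)C[C@](C)(O)C(=O)O | starting material
11 | 2-[(4S)-2,2,4-trimethyl-5-oxo-1,3-dioxolan-4-yl]acetic acid | OC(=O)C[C@]1(C)OC(C)(C)OC1=O | intermediate
12 | (5S)-5-(2-hydroxyethyl)-2,2,5-trimethyl-1,3-dioxolan-4-one | OCC[C@]1(C)OC(C)(C)OC1=O | intermediate
13 | (3S)-3-hydroxy-3-methyloxolan-2-one | O=C1OCC[C@]1(C)O | intermediate
14 | (3S)-3-methyloxolane-2,3-diol (lactol, both anomers) | OC1OCC[C@]1(C)O | intermediate
15 | (3S)-3-methylpent-4-yne-1,3-diol | OCC[C@](C)(O)C#C | intermediate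
16 | (3S)-3-methyl-1,3-bis(triethylsilyloxy)pent-4-yne | CC[Si](CC)(CC)OCC[C@](C)(O[Si](CC)(CC)CC)C#C | intermediate
17 | (3S)-3-methyl-3-(triethylsilyloxy)pent-4-ynal | O=CC[C@](C)(O[Si](CC)(CC)CC)C#C | intermediate
18 | (4R,5S)-5-[(1Z)-3-[tert-butyl(diphenyl)silyl]oxy-2-iodoprop-1-enyl]-4-[(1R,3S)-1-hydroxy-3-methyl-3-(triethylsilyloxy)pent-4-ynyl]-3-methylideneoxolan-2-one | C=C1C(=O)O[C@H](/C=C(/CO[Si](c2ccccc2)(c2ccccc2)C(C)(C)C)I)[C@H]1[C@H](O)C[C@](C)(O[Si](CC)(CC)CC)C#C | intermediate
19 | (R)-2-methylbutanoic acid | CC[C@@H](C)C(=O)O | starting material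
20 | (1R,3S)-1-{(2S,3R)-2-[(1Z)-3-[tert-butyl(diphenyl)silyl]oxy-2-iodoprop-1-enyl]-4-methylidene-5-oxooxolan-3-yl}-3-methyl-3-(triethylsilyloxy)pent-4-ynyl (2R)-2-methylbutanoate | C=C1C(=O)O[C@H](/C=C(/CO[Si](c2ccccc2)(c2ccccc2)C(C)(C)C)I)[C@H]1[C@H](OC(=O)[C@H](C)CC)C[C@](C)(O[Si](CC)(CC)CC)C#C | intermediate
21 | (1R,3S)-1-{(2S,3R)-2-[(1Z)-3-[tert-butyl(diphenyl)silyl]oxy-2-iodoprop-1-enyl]-4-methylidene-5-oxooxolan-3-yl}-3-hydroxy-3-methylpent-4-ynyl (2R)-2-methylbutanoate | C=C1C(=O)O[C@H](/C=C(/CO[Si](c2ccccc2)(c2ccccc2)C(C)(C)C)I)[C@H]1[C@H](OC(=O)[C@H](C)CC)C[C@](C)(O)C#C | intermediate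
22 | carbon monoxide | [C-]#[O+] | starting material
23 | (6R,7R,8R,10S)-15-[tert-butyl(diphenyl)silyl]oxy-10-hydroxy-8-[(2R)-2-methylbutanoyl]oxy-3-oxogermacra-4Z,11(13)-dien-1-yn-12,6-olide | C=C1C(=O)O[C@@H]2/C=C(/CO[Si](c3ccccc3)(c3ccccc3)C(C)(C)C)C(=O)C#C[C@@](C)(O)C[C@@H](OC(=O)[C@H](C)CC)[C@@H]12 | intermediate
24 | (6R,7R,8R,10S)-15-[tert-butyl(diphenyl)silyl]oxy-10-hydroxy-8-[(2R)-2-methylbutanoyl]oxy-1,3-dioxogermacra-4Z,11(13)-dien-12,6-olide | C=C1C(=O)O[C@@H]2/C=C(/CO[Si](c3ccccc3)(c3ccccc3)C(C)(C)C)C(=O)CC(=O)[C@@](C)(O)C[C@@H](OC(=O)[C@H](C)CC)[C@@H]12 | intermediate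
25 | (6R,7R,8R,10S)-15-[tert-butyl(diphenyl)silyl]oxy-3-hydroxy-8-[(2R)-2-methylbutanoyl]oxy-1-oxo-3,10-epoxygermacra-4Z,11(13)-dien-12,6-olide (hemiketal, C3 configuration open) | C=C1C(=O)O[C@@H]2/C=C(/CO[Si](c4ccccc4)(c4ccccc4)C(C)(C)C)C3(O)CC(=O)[C@](C)(C[C@@H](OC(=O)[C@H](C)CC)[C@@H]12)O3 | intermediate
26 | (6R,7R,8R,10S)-15-[tert-butyl(diphenyl)silyl]oxy-8-[(2R)-2-methylbutanoyl]oxy-1-oxo-3,10-epoxygermacra-2,4Z,11(13)-trien-12,6-olide | C=C1C(=O)O[C@@H]2/C=C(/CO[Si](c4ccccc4)(c4ccccc4)C(C)(C)C)C3=CC(=O)[C@](C)(C[C@@H](OC(=O)[C@H](C)CC)[C@@H]12)O3 | intermediate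
27 | (6R,7R,8R,10S)-15-hydroxy-8-[(2R)-2-methylbutanoyl]oxy-1-oxo-3,10-epoxygermacra-2,4Z,11(13)-trien-12,6-olide (CNP0307052.2) | C=C1C(=O)O[C@@H]2/C=C(/CO)C3=CC(=O)[C@](C)(C[C@@H](OC(=O)[C@H](C)CC)[C@@H]12)O3 | target

**Totals**
Total step count: 17. Longest linear sequence: 12 steps (from 10 through steps 6–17).

**Steps most likely to fail**

1. Step 15. Closure of the strained ten-membered ring may lose to intermolecular carbonylative or direct coupling (oligomerisation), or the acylpalladium may be diverted before alkynyl transfer. The fallback uses a Nozaki–Hiyama–Kishi macrocyclisation and oxidation; it sets out from 16 and comes back at 23. Compound 16 is lithiated at the alkyne (n-BuLi, THF, −78 °C) and hydroxymethylated with paraformaldehyde to (4S)-4-methyl-4,6-bis(triethylsilyloxy)hex-2-yn-1-ol F1, which is silylated (TBSCl, imidazole) to its tert-butyldimethylsilyl ether F2. Direct Swern oxidation of the primary triethylsilyl ether gives (3S)-6-[tert-butyl(dimethyl)silyl]oxy-3-methyl-3-(triethylsilyloxy)hex-4-ynal F3. This is joined to 9 under the conditions of step 12 to give the C2-(silyloxymethyl) analogue of 18 F4, and esterified with 19 as in step 13 to the corresponding (2R)-2-methylbutanoate F5. CSA in methanol removes the triethylsilyl and tert-butyldimethylsilyl groups to give the propargylic diol F6, and MnO2 oxidises the primary propargylic alcohol to the iodo ynal F7. CrCl2 with catalytic NiCl2 in DMSO/THF at high dilution adds the C4 vinylchromium to the C3 aldehyde and closes the ten-membered ring as the C3 carbinol (either epimer) F8. MnO2 or Dess–Martin oxidation of this allylic and propargylic alcohol gives 23.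

2. Step 12. The electron-poor, ring-held allylsilane may react too slowly, so that protodesilylation of 9 or loss of the triethylsilyl group under BF3 competes, or simple diastereoselection at C7/C8 may be poor. The fallback uses a Barbier allylation and Mitsunobu inversion; it sets out from 5 and comes back at 20. Compound 5 is acylated with 2-(bromomethyl)acryloyl chloride (2,6-lutidine, CH2Cl2, −20 °C) to (3S,4Z)-6-[tert-butyl(diphenyl)silyl]oxy-5-iodohexa-1,4-dien-3-yl 2-(bromomethyl)prop-2-enoate F9. Ring-closing metathesis as in step 5 gives (5S)-3-(bromomethyl)-5-[(1Z)-3-[tert-butyl(diphenyl)silyl]oxy-2-iodoprop-1-enyl]furan-2(5H)-one F10. Zinc- (or indium-) mediated Barbier allylation of 17 in THF/aq. NH4Cl, through the closed six-membered transition state, should give the 8-epimer of 18 (8S alcohol) F11. Mitsunobu esterification with 19 (PPh3, DIAD, toluene) inverts C8 and gives 20.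

3. Step 16. Hydration may occur at the wrong alkyne carbon or stall before transannular hemiketalisation and dehydration, and the strained ynone may be lost in gold-promoted side reactions. The fallback uses the classical amine route to 3(2H)-furanones, with the α-methylene lactone masked as its amine adduct; it sets out from 23 and comes back at 26. Dimethylamine (THF, 0 °C) adds to C1 of the ynone and to C13 of the α-methylene lactone, giving the 1-dimethylamino enaminone 13-dimethylamino adduct F12. Aqueous acetic acid then brings about attack of O10 on C3, loss of water and hydrolysis of the C1 iminium, giving the 13-dimethylamino-11,13-dihydro derivative of 26 F13. Methyl iodide converts this into the 13-trimethylammonium iodide F14, which is not isolated, and NaHCO3 eliminates trimethylamine to restore C11=C13 and give 26.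

**Further compounds**
F1 | step 15 | (4S)-4-methyl-4,6-bis(triethylsilyloxy)hex-2-yn-1-ol | OCC#C[C@@](C)(O[Si](CC)(CC)CC)CCO[Si](CC)(CC)CC
F2 | step 15 | tert-butyldimethylsilyl ether of F1 | CC(C)(C)[Si](C)(C)OCC#C[C@@](C)(O[Si](CC)(CC)CC)CCO[Si](CC)(CC)CC
F3 | step 15 | (3S)-6-[tert-butyl(dimethyl)silyl]oxy-3-methyl-3-(triethylsilyloxy)hex-4-ynal | CC(C)(C)[Si](C)(C)OCC#C[C@@](C)(O[Si](CC)(CC)CC)CC=O
F4 | step 15 | C2-(tert-butyldimethylsilyloxymethyl) analogue of 18 | C=C1C(=O)O[C@H](/C=C(/CO[Si](c2ccccc2)(c2ccccc2)C(C)(C)C)I)[C@H]1[C@H](O)C[C@](C)(O[Si](CC)(CC)CC)C#CCO[Si](C)(C)C(C)(C)C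
F5 | step 15 | (2R)-2-methylbutanoate of F4 | C=C1C(=O)O[C@H](/C=C(/CO[Si](c2ccccc2)(c2ccccc2)C(C)(C)C)I)[C@H]1[C@H](OC(=O)[C@H](C)CC)C[C@](C)(O[Si](CC)(CC)CC)C#CCO[Si](C)(C)C(C)(C)C
F6 | step 15 | propargylic diol (C3 hydroxymethyl, free O10–H) | C=C1C(=O)O[C@H](/C=C(/CO[Si](c2ccccc2)(c2ccccc2)C(C)(C)C)I)[C@H]1[C@H](OC(=O)[C@H](C)CC)C[C@](C)(O)C#CCO
F7 | step 15 | iodo ynal (C3 aldehyde) | C=C1C(=O)O[C@H](/C=C(/CO[Si](c2ccccc2)(c2ccccc2)C(C)(C)C)I)[C@H]1[C@H](OC(=O)[C@H](C)CC)C[C@](C)(O)C#CC=O
F8 | step 15 | ten-membered C3 carbinol (3-hydroxy analogue of 23, either C3 epimer) | C=C1C(=O)O[C@@H]2/C=C(/CO[Si](c3ccccc3)(c3ccccc3)C(C)(C)C)C(O)C#C[C@@](C)(O)C[C@@H](OC(=O)[C@H](C)CC)[C@@H]12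
F9 | step 12 | (3S,4Z)-6-[tert-butyl(diphenyl)silyl]oxy-5-iodohexa-1,4-dien-3-yl 2-(bromomethyl)prop-2-enoate | C=C(CBr)C(=O)O[C@@H](C=C)/C=C(/CO[Si](c1ccccc1)(c1ccccc1)C(C)(C)C)I
F10 | step 12 | (5S)-3-(bromomethyl)-5-[(1Z)-3-[tert-butyl(diphenyl)silyl]oxy-2-iodoprop-1-enyl]furan-2(5H)-one | O=C1O[C@H](/C=C(/CO[Si](c2ccccc2)(c2ccccc2)C(C)(C)C)I)C=C1CBr
F11 | step 12 | 8-epimer of 18 ((1S,3S)-1-hydroxy side chain) | C=C1C(=O)O[C@H](/C=C(/CO[Si](c2ccccc2)(c2ccccc2)C(C)(C)C)I)[C@H]1[C@@H](O)C[C@](C)(O[Si](CC)(CC)CC)C#C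
F12 | step 16 | 1-dimethylamino enaminone 13-dimethylamino adduct of 23 (C11 configuration open) | CN(C)CC1C(=O)O[C@@H]2/C=C(/CO[Si](c3ccccc3)(c3ccccc3)C(C)(C)C)C(=O)C=C(N(C)C)[C@@](C)(O)C[C@@H](OC(=O)[C@H](C)CC)[C@@H]12
F13 | step 16 | 13-dimethylamino-11,13-dihydro derivative of 26 | CN(C)CC1C(=O)O[C@@H]2/C=C(/CO[Si](c4ccccc4)(c4ccccc4)C(C)(C)C)C3=CC(=O)[C@](C)(C[C@@H](OC(=O)[C@H](C)CC)[C@@H]12)O3
F14 | step 16 | 13-trimethylammonium iodide of F13 | C[N+](C)(C)CC1C(=O)O[C@@H]2/C=C(/CO[Si](c4ccccc4)(c4ccccc4)C(C)(C)C)C3=CC(=O)[C@](C)(C[C@@H](OC(=O)[C@H](C)CC)[C@@H]12)O3.[I-]
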